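| flask | solid substrate | reagent | remark | time |
|---|---|---|---|---|
| teal | 0.38 M | 0.50 equiv (fed, over 80 s) | run made earlier |  |
| green | 0.38 M | 2 equiv (fed, over 80 s) | run made earlier |  |
| red | 0.76 M | 1 equiv (fed, over 80 s) | run made earlier |  |
| flask | 0.38 M | 1.00 equiv (fed, over 80 s) |  | 2.5 h |

| run | time / min | tautomer / % | target / % |
|---|---|---|---|
| teal | 3.00 | 13 | 0 |
| teal | 8.00 | 27 | 12 |
| teal | 30.0 | 25 | 34 |
| teal | 90.0 | 24 | 47 |
| green | 3.00 | 9 | 7 |
| green | 8.00 | 14 | 25 |
| green | 30.0 | 6 | 72 |
| green | 90.0 | 0 | 95 |
| red | 3.00 | 3 | 4 |
| red | 8.00 | 8 | 11 |
| red | 30.0 | 11 | 58 |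
| red | 90.0 | 3 | 88 |

(each reading ± 2 percentage points)

* when, up to 2.5 h, the flask holds most tautomer
* the amount of tautomer, in percent of the solid substrate charged, at that time

Early on the feed is over within 80 s, so I treat the reagent as present from the start and climb the ladder from there. I take the fastest rung, the exchange of starting material and tautomer, as balanced throughout. In the teal run at 90.0 min, target has taken nearly all of the reagent, so I neglect the isomer of the product there and read the tautomer share, tautomer divided by everything that is not target, as 0.453.

The next rung is dissolving. The teal reading at 3.00 min shows 13% tautomer and 0% target, so the share puts 28.7% of the charge in solution, a rate of 0.0957 min⁻¹ of the charge. At the same concentration, I expect the solid in the flask to last about 10.4 min, longer than the feed.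

The last rung is the drain into target and isomer, and I place the peak, as my own estimate, where the solid ends. The teal balance at 30.0 min leaves a gap of 10.8%, which I assign to the isomer. The flask has twice the teal reagent and half the green, so as a rough guess I take the geometric mean of the teal and green target readings at 8.00 min, which is 17.3%, and I carry the teal gap over unchanged, having no reading of it at this charge. The share then gives 32.6%.

The forecast gives 18% at 0.7 h, holding that “Near 45 min the solid and dissolved starting material run out”; my time is earlier.

The flask gives 23.1% at 0.183 h.

    starting material ⇌ tautomer (K = 0.913, k = 0.503 min⁻¹)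
    starting material + reagent ⇌ isomer of the product (K = 3.94 L mol⁻¹, k = 0.466 L mol⁻¹ min⁻¹)
    reagent + tautomer → target (k = 0.581 L mol⁻¹ min⁻¹)
    solid substrate ⇌ starting material, rate k4*(cs4 - [starting material]) while solid is left; crystals form when [starting material] > cs4 (solubility = 0.160 M, k = 0.554 min⁻¹)

While solid stood in the flask, still 76.5% at 0.0222 h, dissolving fed starting material, which exchanged with tautomer at a relaxation half-life of 0.658 min. At 0.183 h the solid stood at 0%, with 25.7% target and 20.5% isomer, and from there reagent and tautomer carried target to 91.3% by 2.50 h. Those peak amounts give 24.4% by the share. In the neighbour flask with 0.250 equiv of reagent, 24.9% target at 2.50 h gives 34.0% by the share, and that flask holds 35.8% tautomer.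

The numbers in the tables stem from a simulated flask for substances that don't exist, and the scatter is random.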